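**Strategy**

Ring A is disconnected at C8–C8a and C4a–C5 and built last onto a finished ring C. The feature exploited is that ring A (C4a, C5, C6, C7, C8, C8a) bears contiguous oxygens at C5, C6 and C7: these carbons plus C8 make up one trioxygenated bis(silyloxy)diene, while C4a=C8a is the bromine-bearing α,β double bond of a 4-pyranone. One operation forms both bonds, closes ring A and aromatises it by loss of HBr, methanol and silyl groups, giving a 6-benzyloxy-5,7-dihydroxyflavone. The precursor is a 5-bromo-4-pyranone that already carries ring B at C2 and the C3 oxygen as a pivalate; the bromine sets the oxidation level.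

Key step: step 9

Remark 1: the C3 oxygen is carried as a pivalate, not an alkoxymethyl ether, because the silyl triflate of the key step would ionise an acetal; the acyloxy group also makes the pyranone more electrophilic and is later removed by methanolysis without touching benzyl ethers.
Remark 2: the two sulfate monoesters of the end game are drawn as free acids, as in the target SMILES. In practice the first would be isolated as its sodium salt (bicarbonate work-up, which also removes pyridine before the hydrogenolysis) and the target set free at the end on a sulfonic acid resin in its acid form.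
Remark 3: steps 1–4 use pyranone numbering; from step 9 on, positions are given in flavone numbering (O1, C2, C3, C4, C4a, C5–C8, C8a).

**Route**

Step 1
Reactants: 1 pyromeconic acid (3-hydroxy-4H-pyran-4-one)
Product: 2 2-bromo-3-hydroxy-4H-pyran-4-one
Conditions: NBS, MeCN, 0 → 23 °C
Reagents that add atoms: N-bromosuccinimide, O=C1CCC(=O)N1Br
Why: Electrophilic halogenation of the enolic pyranone should occur at C2, the enol β-carbon between the hydroxyl and the ring oxygen, which is the position at which 3-hydroxy-4-pyranones take up electrophiles.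

Step 2
Reactants: 2 2-bromo-3-hydroxy-4H-pyran-4-one
Product: 3 2-bromo-4-oxo-4H-pyran-3-yl 2,2-dimethylpropanoate
Conditions: PivCl, Et3N, DMAP (cat.), CH2Cl2, 0 °C
Reagents that add atoms: pivaloyl chloride, CC(C)(C)C(Cl)=O
Why: O-acylation of an acidic enol (esterification) masks the metal-chelating hydroxy-pyranone unit before the cross-coupling and installs a group that is stable to Lewis acid.

Step 3
Reactants: 3 2-bromo-4-oxo-4H-pyran-3-yl 2,2-dimethylpropanoate; 4 4-(benzyloxy)phenylboronic acid
Product: 5 2-[4-(benzyloxy)phenyl]-4-oxo-4H-pyran-3-yl 2,2-dimethylpropanoate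
Conditions: Pd(PPh3)4 (5 mol %), K3PO4 (anhydrous), 1,4-dioxane, 80 °C
Reagents that add atoms: none
Why: Suzuki–Miyaura coupling, in which the C2–Br bond is a vinylogous acyl bromide that should add quickly to zerovalent palladium, while the anhydrous phosphate base spares the activated pivalate and the base-sensitive pyranone.

Step 4
Reactants: 5 2-[4-(benzyloxy)phenyl]-4-oxo-4H-pyran-3-yl 2,2-dimethylpropanoate
Product: 6 2-[4-(benzyloxy)phenyl]-5-bromo-4-oxo-4H-pyran-3-yl 2,2-dimethylpropanoate
Conditions: NBS, MeCN, 23 → 50 °C, dark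
Reagents that add atoms: N-bromosuccinimide, O=C1CCC(=O)N1Br
Why: Electrophilic α-bromination of a vinylogous ester: C5 is the β-carbon of the ring enol ether O1–C6=C5 and the only free nucleophilic ring carbon, whereas the benzyloxyphenyl ring has its oxygen lone pair engaged in push–pull conjugation with the pyranone.

Step 5
Reactants: 7 methyl acetoacetate
Product: 8 methyl 2-diazo-3-oxobutanoate
Conditions: 4-acetamidobenzenesulfonyl azide, Et3N, MeCN, 0 → 23 °C
Reagents that add atoms: 4-acetamidobenzenesulfonyl azide, CC(=O)Nc1ccc(cc1)S(=O)(=O)N=[N+]=[N-]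
Why: Regitz diazo transfer to the doubly activated methylene of a β-keto ester.

Step 6
Reactants: 8 methyl 2-diazo-3-oxobutanoate; 9 benzyl alcohol
Product: 10 methyl 2-(benzyloxy)-3-oxobutanoate (racemic)
Conditions: Rh2(OAc)4 (1 mol %), CH2Cl2, 40 °C, slow addition of 8
Reagents that add atoms: none
Why: Rhodium-carbenoid O–H insertion of a diazo-β-keto ester into a primary alcohol places the future C6 oxygen, already benzylated, on the central carbon.

Step 7
Reactants: 10 methyl 2-(benzyloxy)-3-oxobutanoate
Product: 11 methyl 2-(benzyloxy)-3-(trimethylsilyloxy)but-2-enoate (E/Z mixture)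
Conditions: TMSCl, Et3N, toluene, 23 °C
Reagents that add atoms: chlorotrimethylsilane, C[Si](C)(C)Cl
Why: Silyl enol ether formation by soft enolisation of the β-keto ester; the double-bond geometry, and even a share of the terminal enol ether isomer, is immaterial because all converge on the same diene in step 8.

Step 8
Reactants: 11 methyl 2-(benzyloxy)-3-(trimethylsilyloxy)but-2-enoate
Product: 12 2-(benzyloxy)-1-methoxy-1,3-bis(trimethylsilyloxy)buta-1,3-diene (ketene acetal geometry immaterial)
Conditions: LDA (commercial solution), THF, −78 °C; TMSCl, −78 → 20 °C; used crude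
Reagents that add atoms: chlorotrimethylsilane, C[Si](C)(C)Cl
Why: Vinylogous (γ) deprotonation of the β-silyloxy enoate and O-silylation of the dienolate is the standard preparation of 1-alkoxy-1,3-bis(silyloxy)butadienes, including 2-substituted ones.

Step 9
Reactants: 6 2-[4-(benzyloxy)phenyl]-5-bromo-4-oxo-4H-pyran-3-yl 2,2-dimethylpropanoate; 12 2-(benzyloxy)-1-methoxy-1,3-bis(trimethylsilyloxy)buta-1,3-diene
Product: 16 6-(benzyloxy)-2-[4-(benzyloxy)phenyl]-5,7-dihydroxy-4-oxo-4H-chromen-3-yl 2,2-dimethylpropanoate, via 4-silyloxypyrylium triflate 13 (not isolated), via angular bromide adduct 14 (not isolated), via 5,7-bis(trimethylsilyl) ether 15 (not isolated)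
Conditions: TMSOTf (1.3 equiv), CH2Cl2, 23 °C; 12 (1.5 equiv), −78 → 0 °C; 2,6-lutidine, 0 → 23 °C; 1 M HCl, THF
Reagents that add atoms: none
Why: Proposed new method: O-silylation turns the pyranone into 4-silyloxypyrylium 13, whose unsubstituted carbon next to the ring oxygen (future C8a) takes up the CH2 terminus of 12 (future C8) in a Mukaiyama–Michael addition, and the bromo silyl enol ether so formed (future C4a) then adds to the silyl-activated vinylogous ester carbon (future C5), a stepwise ionic [4+2] that gives angular bromide 14. The closest known reactions are the cycloaddition–aromatisation of 1-alkoxy-1,3-bis(silyloxy)dienes with halo-quinones and the silyl-triflate-mediated Michael and tandem Michael annulations of silyloxy dienes with 4-silyloxy(benzo)pyrylium salts; new is their union on a monocyclic α-bromo-4-pyranone, where bromide loss offers an irreversible exit that the halogen-free series lacks. Ring A (six-membered) is closed by the second C–C bond in a favoured 6-endo-trig conjugate attack of C4a on C5, or by a concerted suprafacial [4+2] if both bonds form together. Silyl triflate should then expel MeOSiMe3 from the C5 mixed acetal with loss of H8, and the resulting cyclohexadiene should lose bromide from C4a through an arenium ion stabilised by the C6 benzyloxy group, which gives up H8a to lutidine, so the cis relation of H8a and Br is no obstacle; acid work-up cleaves the two aryl silyl ethers of 15. No stereocentre survives, so none needs control. The selectivity required is regiochemical (C8 to C8a, C5 to C4a) and is secured by attack at the unhindered, non-arylated α-position of the pyrylium, by the diene reacting through its terminal CH2, and by the intramolecular second bond.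

Step 10
Reactants: 16 6-(benzyloxy)-2-[4-(benzyloxy)phenyl]-5,7-dihydroxy-4-oxo-4H-chromen-3-yl 2,2-dimethylpropanoate
Product: 17 6,7-bis(benzyloxy)-2-[4-(benzyloxy)phenyl]-5-hydroxy-4-oxo-4H-chromen-3-yl 2,2-dimethylpropanoate
Conditions: BnBr (1.1 equiv), K2CO3, DMF, 23 °C
Reagents that add atoms: benzyl bromide, BrCc1ccccc1
Why: Williamson etherification should be selective for the acidic 7-OH (para to the carbonyl), because the 5-OH is locked in a hydrogen bond to C4=O and does not alkylate under mild carbonate conditions.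

Step 11
Reactants: 17 6,7-bis(benzyloxy)-2-[4-(benzyloxy)phenyl]-5-hydroxy-4-oxo-4H-chromen-3-yl 2,2-dimethylpropanoate
Product: 18 6,7-bis(benzyloxy)-2-[4-(benzyloxy)phenyl]-3,5-dihydroxy-4H-chromen-4-one
Conditions: K2CO3, MeOH–THF, 0 → 23 °C; aq. NH4Cl
Reagents that add atoms: none
Why: Base-mediated transesterification (methanolysis) of an enol ester whose leaving group is the stabilised flavonol 3-oxide; benzyl ethers are inert.

Step 12
Reactants: 18 6,7-bis(benzyloxy)-2-[4-(benzyloxy)phenyl]-3,5-dihydroxy-4H-chromen-4-one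
Product: 19 6,7-bis(benzyloxy)-2-[4-(benzyloxy)phenyl]-5-hydroxy-4-oxo-4H-chromen-3-yl hydrogen sulfate
Conditions: SO3·pyridine (5 equiv), pyridine, 50 °C; aq. NaHCO3
Reagents that add atoms: sulfur trioxide–pyridine complex, [O-]S(=O)(=O)[n+]1ccccc1
Why: O-sulfonation with an amine–SO3 complex should take the 3-OH only, since the chelated peri 5-OH is the least reactive hydroxyl of a flavonol and all other oxygens are benzylated.

Step 13
Reactants: 19 6,7-bis(benzyloxy)-2-[4-(benzyloxy)phenyl]-5-hydroxy-4-oxo-4H-chromen-3-yl hydrogen sulfate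
Product: 20 5,6,7-trihydroxy-2-(4-hydroxyphenyl)-4-oxo-4H-chromen-3-yl hydrogen sulfate (6-hydroxykaempferol 3-O-sulfate)
Conditions: H2 (1 atm), Pd/C (10% palladium on carbon), MeOH–THF, 23 °C; sulfonic acid resin (acid form), 0 °C
Reagents that add atoms: none
Why: Catalytic hydrogenolysis of the three benzyl ethers under neutral conditions should leave the sulfate monoester salt and the tetrasubstituted C2=C3 bond untouched.

**Compound list**

1 | pyromeconic acid (3-hydroxy-4H-pyran-4-one) | O=c1ccocc1O | starting material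
2 | 2-bromo-3-hydroxy-4H-pyran-4-one | O=c1ccoc(Br)c1O | intermediate
3 | 2-bromo-4-oxo-4H-pyran-3-yl 2,2-dimethylpropanoate | CC(C)(C)C(=O)Oc1c(Br)occc1=O | intermediate
4 | 4-(benzyloxy)phenylboronic acid | OB(O)c1ccc(OCc2ccccc2)cc1 | starting material
5 | 2-[4-(benzyloxy)phenyl]-4-oxo-4H-pyran-3-yl 2,2-dimethylpropanoate | CC(C)(C)C(=O)Oc1c(-c2ccc(OCc3ccccc3)cc2)occc1=O | intermediate
6 | 2-[4-(benzyloxy)phenyl]-5-bromo-4-oxo-4H-pyran-3-yl 2,2-dimethylpropanoate | CC(C)(C)C(=O)Oc1c(-c2ccc(OCc3ccccc3)cc2)occ(Br)c1=O | intermediate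
7 | methyl acetoacetate (methyl 3-oxobutanoate) | CC(=O)CC(=O)OC | starting material
8 | methyl 2-diazo-3-oxobutanoate | COC(=O)C(=[N+]=[N-])C(C)=O | intermediate
9 | benzyl alcohol | OCc1ccccc1 | starting material
10 | methyl 2-(benzyloxy)-3-oxobutanoate (racemic) | COC(=O)C(OCc1ccccc1)C(C)=O | intermediate
11 | methyl 2-(benzyloxy)-3-(trimethylsilyloxy)but-2-enoate (E/Z mixture) | COC(=O)C(OCc1ccccc1)=C(C)O[Si](C)(C)C | intermediate
12 | 2-(benzyloxy)-1-methoxy-1,3-bis(trimethylsilyloxy)buta-1,3-diene (ketene acetal geometry immaterial) | C=C(O[Si](C)(C)C)C(OCc1ccccc1)=C(OC)O[Si](C)(C)C | intermediate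
13 | 2-[4-(benzyloxy)phenyl]-5-bromo-3-(pivaloyloxy)-4-(trimethylsilyloxy)pyrylium triflate | C[Si](C)(C)Oc1c(Br)c[o+]c(-c2ccc(OCc3ccccc3)cc2)c1OC(=O)C(C)(C)C.[O-]S(=O)(=O)C(F)(F)F | intermediate (not isolated)
14 | 6-(benzyloxy)-2-[4-(benzyloxy)phenyl]-4a-bromo-5-methoxy-4-oxo-5,7-bis(trimethylsilyloxy)-4a,5,8,8a-tetrahydro-4H-chromen-3-yl 2,2-dimethylpropanoate (racemic; cis ring fusion expected, C5 epimers; all stereocentres are lost within the step) | CC(C)(C)C(=O)OC1=C(c2ccc(OCc3ccccc3)cc2)OC2CC(O[Si](C)(C)C)=C(OCc3ccccc3)C(OC)(O[Si](C)(C)C)C2(Br)C1=O | intermediate (not isolated)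
15 | 6-(benzyloxy)-2-[4-(benzyloxy)phenyl]-4-oxo-5,7-bis(trimethylsilyloxy)-4H-chromen-3-yl 2,2-dimethylpropanoate | CC(C)(C)C(=O)Oc1c(-c2ccc(OCc3ccccc3)cc2)oc2cc(O[Si](C)(C)C)c(OCc3ccccc3)c(O[Si](C)(C)C)c2c1=O | intermediate (not isolated)
16 | 6-(benzyloxy)-2-[4-(benzyloxy)phenyl]-5,7-dihydroxy-4-oxo-4H-chromen-3-yl 2,2-dimethylpropanoate | CC(C)(C)C(=O)Oc1c(-c2ccc(OCc3ccccc3)cc2)oc2cc(O)c(OCc3ccccc3)c(O)c2c1=O | intermediate
17 | 6,7-bis(benzyloxy)-2-[4-(benzyloxy)phenyl]-5-hydroxy-4-oxo-4H-chromen-3-yl 2,2-dimethylpropanoate | CC(C)(C)C(=O)Oc1c(-c2ccc(OCc3ccccc3)cc2)oc2cc(OCc3ccccc3)c(OCc3ccccc3)c(O)c2c1=O | intermediate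
18 | 6,7-bis(benzyloxy)-2-[4-(benzyloxy)phenyl]-3,5-dihydroxy-4H-chromen-4-one | O=c1c(O)c(-c2ccc(OCc3ccccc3)cc2)oc2cc(OCc3ccccc3)c(OCc3ccccc3)c(O)c12 | intermediate
19 | 6,7-bis(benzyloxy)-2-[4-(benzyloxy)phenyl]-5-hydroxy-4-oxo-4H-chromen-3-yl hydrogen sulfate | O=c1c(OS(=O)(=O)O)c(-c2ccc(OCc3ccccc3)cc2)oc2cc(OCc3ccccc3)c(OCc3ccccc3)c(O)c12 | intermediate
20 | 5,6,7-trihydroxy-2-(4-hydroxyphenyl)-4-oxo-4H-chromen-3-yl hydrogen sulfate | O=c1c(OS(=O)(=O)O)c(-c2ccc(O)cc2)oc2cc(O)c(O)c(O)c12 | target

**Totals**

Total step count: 13 (four to pyranone 6, four to diene 12, the key step, four to the target).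
Longest linear sequence: 9 steps (1 → 2 → 3 → 5 → 6 → 16 → 17 → 18 → 19 → 20; the diene arm 7 → 8 → 10 → 11 → 12 joins with the same length).

**Steps most likely to fail**

Step 9 (ring A annulation). The sequence may stop after the first C–C bond, because the bromo silyl enol ether is a weak nucleophile towards the vinylogous ester. The 2H-pyran intermediate may open by cleavage of the O1–C8a bond (retro-oxa-Michael). Bromine may also be lost as an electrophile, which would leave ring A at a non-aromatic dihydro level. The fallback uses known flavone chemistry and abandons the pyranone and diene arms altogether. It therefore sets out from no numbered intermediate (none of compounds 1–19 is used) but from purchased scutellarein F1, and it comes back to the route at target 20. Exhaustive benzylation (BnBr, K2CO3, DMF, 80 °C) should give 5,6,7-tris(benzyloxy)-2-[4-(benzyloxy)phenyl]-4H-chromen-4-one F2. Epoxidation of its C2=C3 bond with dimethyldioxirane (acetone–CH2Cl2, 0 °C) should give the 2,3-epoxide F3, which a catalytic amount of TsOH should open and tautomerise to the 3-hydroxyflavone F4. F4 has a single free hydroxyl, so sulfation as in step 12 should give the 3-hydrogen sulfate F5, and hydrogenolysis as in step 13 should give 20.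

Step 4 (C5 bromination). Bromination may stray onto the electron-rich benzyloxyphenyl ring or remain incomplete on the acyloxy-deactivated pyranone. The fallback sets out from 3 and comes back at 6 by reversing the order of events. NBS would brominate C5 of 3 while no arene is present, giving 2,5-dibromo-4-oxo-4H-pyran-3-yl 2,2-dimethylpropanoate F6. A site-selective Suzuki–Miyaura coupling with 4 under the conditions of step 3 should then engage only the C2 bromide, the vinylogous acyl bromide, and leave the slower α-bromide at C5 in place, which is compound 6.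

Step 12 (sulfation). Conversion of the hindered, weakly hydrogen-bonded 3-OH may be incomplete, some sulfation of the 5-OH may occur, and the sulfate may be lost by solvolysis during isolation of the polar salt. The fallback sets out from 18 and comes back at 20 through a protected sulfate. Treatment with 2,2,2-trichloroethyl chlorosulfate (Et3N, DMAP, THF) should give the neutral, chromatographable mixed diester 6,7-bis(benzyloxy)-2-[4-(benzyloxy)phenyl]-5-hydroxy-4-oxo-4H-chromen-3-yl 2,2,2-trichloroethyl sulfate F7. Pd/C with ammonium formate in MeOH should then remove the trichloroethyl group by reductive fragmentation and the benzyl ethers by transfer hydrogenolysis in one operation, giving 20 after contact with the acid resin.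

**Further compounds**

F1 | step 9 | scutellarein (5,6,7-trihydroxy-2-(4-hydroxyphenyl)-4H-chromen-4-one; purchased) | O=c1cc(-c2ccc(O)cc2)oc2cc(O)c(O)c(O)c12
F2 | step 9 | 5,6,7-tris(benzyloxy)-2-[4-(benzyloxy)phenyl]-4H-chromen-4-one | O=c1cc(-c2ccc(OCc3ccccc3)cc2)oc2cc(OCc3ccccc3)c(OCc3ccccc3)c(OCc3ccccc3)c12
F3 | step 9 | 5,6,7-tris(benzyloxy)-2-[4-(benzyloxy)phenyl]-2,3-epoxy-2,3-dihydro-4H-chromen-4-one (racemic, cis-fused epoxide) | O=C1C2OC2(c2ccc(OCc3ccccc3)cc2)Oc2cc(OCc3ccccc3)c(OCc3ccccc3)c(OCc3ccccc3)c12
F4 | step 9 | 5,6,7-tris(benzyloxy)-2-[4-(benzyloxy)phenyl]-3-hydroxy-4H-chromen-4-one | O=c1c(O)c(-c2ccc(OCc3ccccc3)cc2)oc2cc(OCc3ccccc3)c(OCc3ccccc3)c(OCc3ccccc3)c12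
F5 | step 9 | 5,6,7-tris(benzyloxy)-2-[4-(benzyloxy)phenyl]-4-oxo-4H-chromen-3-yl hydrogen sulfate | O=c1c(OS(=O)(=O)O)c(-c2ccc(OCc3ccccc3)cc2)oc2cc(OCc3ccccc3)c(OCc3ccccc3)c(OCc3ccccc3)c12
F6 | step 4 | 2,5-dibromo-4-oxo-4H-pyran-3-yl 2,2-dimethylpropanoate | CC(C)(C)C(=O)Oc1c(Br)occ(Br)c1=O
F7 | step 12 | 6,7-bis(benzyloxy)-2-[4-(benzyloxy)phenyl]-5-hydroxy-4-oxo-4H-chromen-3-yl 2,2,2-trichloroethyl sulfate | O=c1c(OS(=O)(=O)OCC(Cl)(Cl)Cl)c(-c2ccc(OCc3ccccc3)cc2)oc2cc(OCc3ccccc3)c(OCc3ccccc3)c(O)c12
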